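## Retrosynthetic overview

1. The target is opened at the C(spiro)–CH2 bond: a fluoride-released 4-arylsyringol phenoxide attacks a primary tosylate through its para carbon (alkylative dearomatization), so the seven-membered ring and the dienone form together in the last step.
2. The tosylate acetate comes from an all-syn 1-aryl-2,3-dimethylbutane-1,4-diol, itself from a γ-lactone whose α-methyl (C8) is set by enolate methylation anti to the C7 methyl.
3. The cis-β-methyl-γ-aryl lactone comes from a syn homoallylic alcohol (hydroboration, oxidative lactonization), made by Brown (Z)-crotylboration of a biaryl aldehyde (sets C6 and C7).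
4. The biaryl bond is made first by Suzuki coupling. Ring order: biaryl, then a temporary lactone, then the spiro seven-membered ring and dienone.

Assumption: 1 and 2 are catalogue compounds; in names ArT = 2-[3,5-dimethoxy-4-(triisopropylsilyloxy)phenyl]-3,4,5-trimethoxyphenyl, and the chain atoms are called C6 (ArCH–O), C7, C8 (CHMe) and C9 (CH2).

## Route

Step 1
Reactants: 1 2-bromo-3,4,5-trimethoxybenzaldehyde; 2 2,6-dimethoxy-4-(4,4,5,5-tetramethyl-1,3,2-dioxaborolan-2-yl)phenol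
Product: 3 4'-hydroxy-3',4,5,5',6-pentamethoxy-[1,1'-biphenyl]-2-carbaldehyde
Conditions: Pd(OAc)2 (3 mol%), SPhos (6 mol%), K3PO4, PhMe/H2O 10:1, 80 °C
Reagents that add atoms: none
Why: Suzuki–Miyaura coupling; the ortho-formyl group speeds oxidative addition and SPhos tolerates the di-ortho-substituted bromide, and no stereo element arises because the phenol ring is symmetric.

Step 2
Reactants: 3 4'-hydroxy-3',4,5,5',6-pentamethoxy-[1,1'-biphenyl]-2-carbaldehyde
Product: 4 3',4,5,5',6-pentamethoxy-4'-(triisopropylsilyloxy)-[1,1'-biphenyl]-2-carbaldehyde (ArT-CHO)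
Conditions: TIPSOTf, 2,6-lutidine, CH2Cl2, 0 °C to rt
Reagents that add atoms: triisopropylsilyl triflate, CC(C)[Si](OS(=O)(=O)C(F)(F)F)(C(C)C)C(C)C
Why: Silyl triflate silylation of the hindered phenol; the TIPS ether survives borane, LDA, hydride and TsCl and later serves as the fluoride-releasable phenoxide.

Step 3
Reactants: 4 ArT-CHO
Product: 6 (1R,2S)-2-methyl-1-ArT-but-3-en-1-ol, via borinate ester 5 (not isolated)
Conditions: (Z)-crotyl-B(Ipc)2 [cis-2-butene, n-BuLi, KOt-Bu; (+)-Ipc2BOMe (Ipc from (−)-α-pinene); BF3·OEt2], THF, −78 °C; then NaBO3·4H2O, THF/H2O, rt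
Reagents that add atoms: (Z)-crotyldiisopinocampheylborane, C/C=C\CB([C@H]1C[C@H]2C[C@@H]([C@@H]1C)C2(C)C)[C@H]1C[C@H]2C[C@@H]([C@@H]1C)C2(C)C
Why: Brown asymmetric crotylboration through a closed Zimmerman–Traxler chair; the (Z)-crotyl geometry gives the syn C6–OH/C7–Me pair and the (−)-α-pinene-derived Ipc groups direct Re-face addition, setting C6 (R) and C7 (S).

Step 4
Reactants: 6 (1R,2S)-2-methyl-1-ArT-but-3-en-1-ol
Product: 8 (1R,2S)-2-methyl-1-ArT-butane-1,4-diol, via B-alkyl-9-BBN adduct 7 (not isolated)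
Conditions: 9-BBN (2.5 equiv), THF, 0 °C to rt; then NaBO3·4H2O, H2O, rt
Reagents that add atoms: sodium perborate, [Na+].[Na+].O[B-]1(O)OO[B-](O)(O)OO1 (oxygen of the new OH); 9-BBN, B1C2CCCC1CCC2 (boron present in 7 only)
Why: Anti-Markovnikov hydroboration–oxidation of the terminal alkene; no stereocenter is formed or touched, and perborate spares the aryl silyl ether.

Step 5
Reactants: 8 (1R,2S)-2-methyl-1-ArT-butane-1,4-diol
Product: 10 (4S,5R)-4-methyl-5-ArT-dihydrofuran-2(3H)-one (cis), via lactol 9 (not isolated)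
Conditions: TEMPO (20 mol%), PhI(OAc)2 (2.5 equiv), CH2Cl2, rt
Reagents that add atoms: none
Why: Oxidative lactonization; TEMPO/PhI(OAc)2 oxidizes the primary alcohol in preference to the hindered benzylic one, the aldehyde closes to the lactol and is oxidized on to the lactone with C6 and C7 unchanged.

Step 6
Reactants: 10 (4S,5R)-4-methyl-5-ArT-dihydrofuran-2(3H)-one
Product: 12 (3S,4S,5R)-3,4-dimethyl-5-ArT-dihydrofuran-2(3H)-one, via lithium enolate 11 (not isolated)
Conditions: LDA (1.1 equiv), THF, −78 °C; MeI, −78 to −40 °C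
Reagents that add atoms: iodomethane, CI; LDA, [Li+].CC(C)[N-]C(C)C (lithium counter-ion of 11 only)
Why: Lactone enolate alkylation; MeI enters the enolate face anti to the adjacent C7 methyl and the cis C6 aryl (both on the other face), setting C8 as the 3,4-trans isomer.

Step 7
Reactants: 12 (3S,4S,5R)-3,4-dimethyl-5-ArT-dihydrofuran-2(3H)-one
Product: 13 (1R,2S,3S)-2,3-dimethyl-1-ArT-butane-1,4-diol
Conditions: LiBH4, THF, 0 °C to rt
Reagents that add atoms: none
Why: Hydride reduction of the lactone to the 1,4-diol; the non-basic reagent does not epimerize C8 and leaves the aryl TIPS ether intact.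

Step 8
Reactants: 13 (1R,2S,3S)-2,3-dimethyl-1-ArT-butane-1,4-diol
Product: 15 (1R,2S,3S)-2,3-dimethyl-4-(tosyloxy)-1-ArT-butyl acetate, via hydroxy tosylate 14 (not isolated)
Conditions: TsCl (1.1 equiv), Et3N, Me3N·HCl (10 mol%), CH2Cl2, 0 °C; then Ac2O, DMAP, 0 °C to rt
Reagents that add atoms: p-toluenesulfonyl chloride, Cc1ccc(cc1)S(Cl)(=O)=O; acetic anhydride, CC(=O)OC(C)=O
Why: Chemoselective sulfonylation of the unhindered primary alcohol, then DMAP-catalysed acetylation of the hindered benzylic alcohol in the same pot before it can close to the tetrahydrofuran; no stereocenter is touched.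

Step 9
Reactants: 15 (1R,2S,3S)-2,3-dimethyl-4-(tosyloxy)-1-ArT-butyl acetate
Product: 17 (7R,8S,9R)-2,3,3',4,5'-pentamethoxy-7,8-dimethyl-4'-oxo-6,7,8,9-tetrahydrospiro[benzo[7]annulene-5,1'-cyclohexane]-2',5'-dien-9-yl acetate (CNP0143674.1), via cesium phenoxide 16 (not isolated)
Conditions: CsF (3 equiv), DMF (0.004 M, slow addition), rt to 70 °C
Reagents that add atoms: cesium fluoride, [Cs+].[F-] (cesium counter-ion of 16 only; no atoms in 17)
Why: Proposed new method: fluoride strips the TIPS group to a phenoxide whose oxygen cannot reach C9 within the molecule, so the only intramolecular pathway is SN2 attack of the para carbon (ipso to the twisted biaryl bond, its π lobe pointing at the ortho side chain) on the primary tosylate in a 7-exo-tet closure, with high dilution suppressing intermolecular O-alkylation; the closest known reaction type is Winstein Ar1-5/Ar1-6 phenolate para-alkylation and fluoride-triggered alkylative dearomatization of silyl aryl ether sulfonates, the spiro carbon is not stereogenic and C6–C8 are untouched.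

## Compound list

1 | 2-bromo-3,4,5-trimethoxybenzaldehyde | COc1cc(C=O)c(Br)c(OC)c1OC | starting material
2 | 2,6-dimethoxy-4-(4,4,5,5-tetramethyl-1,3,2-dioxaborolan-2-yl)phenol | COc1cc(cc(OC)c1O)B1OC(C)(C)C(C)(C)O1 | starting material
3 | 4'-hydroxy-3',4,5,5',6-pentamethoxy-[1,1'-biphenyl]-2-carbaldehyde | COc1cc(C=O)c(c(OC)c1OC)-c1cc(OC)c(O)c(OC)c1 | intermediate
4 | 3',4,5,5',6-pentamethoxy-4'-(triisopropylsilyloxy)-[1,1'-biphenyl]-2-carbaldehyde | COc1cc(C=O)c(c(OC)c1OC)-c1cc(OC)c(O[Si](C(C)C)(C(C)C)C(C)C)c(OC)c1 | intermediate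
5 | diisopinocampheylborinate ester of 6 | C=C[C@H](C)[C@@H](OB([C@H]1C[C@H]2C[C@@H]([C@@H]1C)C2(C)C)[C@H]1C[C@H]2C[C@@H]([C@@H]1C)C2(C)C)c1cc(OC)c(OC)c(OC)c1-c1cc(OC)c(O[Si](C(C)C)(C(C)C)C(C)C)c(OC)c1 | intermediate (not isolated)
6 | (1R,2S)-2-methyl-1-ArT-but-3-en-1-ol | C=C[C@H](C)[C@@H](O)c1cc(OC)c(OC)c(OC)c1-c1cc(OC)c(O[Si](C(C)C)(C(C)C)C(C)C)c(OC)c1 | intermediate
7 | B-alkyl-9-BBN adduct of 6 (boron on C9) | B1(CC[C@H](C)[C@@H](O)c3cc(OC)c(OC)c(OC)c3-c4cc(OC)c(O[Si](C(C)C)(C(C)C)C(C)C)c(OC)c4)C2CCCC1CCC2 | intermediate (not isolated)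
8 | (1R,2S)-2-methyl-1-ArT-butane-1,4-diol | OCC[C@H](C)[C@@H](O)c1cc(OC)c(OC)c(OC)c1-c1cc(OC)c(O[Si](C(C)C)(C(C)C)C(C)C)c(OC)c1 | intermediate
9 | (4S,5R)-4-methyl-5-ArT-tetrahydrofuran-2-ol (lactol, anomer mixture) | OC1C[C@H](C)[C@@H](O1)c2cc(OC)c(OC)c(OC)c2-c3cc(OC)c(O[Si](C(C)C)(C(C)C)C(C)C)c(OC)c3 | intermediate (not isolated)
10 | (4S,5R)-4-methyl-5-ArT-dihydrofuran-2(3H)-one | O=C1C[C@H](C)[C@@H](O1)c2cc(OC)c(OC)c(OC)c2-c3cc(OC)c(O[Si](C(C)C)(C(C)C)C(C)C)c(OC)c3 | intermediate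
11 | lithium enolate of 10 | [Li+].[O-]C1=C[C@H](C)[C@@H](O1)c2cc(OC)c(OC)c(OC)c2-c3cc(OC)c(O[Si](C(C)C)(C(C)C)C(C)C)c(OC)c3 | intermediate (not isolated)
12 | (3S,4S,5R)-3,4-dimethyl-5-ArT-dihydrofuran-2(3H)-one | O=C1[C@@H](C)[C@H](C)[C@@H](O1)c2cc(OC)c(OC)c(OC)c2-c3cc(OC)c(O[Si](C(C)C)(C(C)C)C(C)C)c(OC)c3 | intermediate
13 | (1R,2S,3S)-2,3-dimethyl-1-ArT-butane-1,4-diol | OC[C@@H](C)[C@H](C)[C@@H](O)c1cc(OC)c(OC)c(OC)c1-c1cc(OC)c(O[Si](C(C)C)(C(C)C)C(C)C)c(OC)c1 | intermediate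
14 | (2S,3S,4R)-4-hydroxy-2,3-dimethyl-4-ArT-butyl 4-methylbenzenesulfonate | Cc1ccc(cc1)S(=O)(=O)OC[C@@H](C)[C@H](C)[C@@H](O)c1cc(OC)c(OC)c(OC)c1-c1cc(OC)c(O[Si](C(C)C)(C(C)C)C(C)C)c(OC)c1 | intermediate (not isolated)
15 | (1R,2S,3S)-2,3-dimethyl-4-(tosyloxy)-1-ArT-butyl acetate | Cc1ccc(cc1)S(=O)(=O)OC[C@@H](C)[C@H](C)[C@@H](OC(C)=O)c1cc(OC)c(OC)c(OC)c1-c1cc(OC)c(O[Si](C(C)C)(C(C)C)C(C)C)c(OC)c1 | intermediate
16 | cesium phenoxide of desilylated 15 | [Cs+].Cc1ccc(cc1)S(=O)(=O)OC[C@@H](C)[C@H](C)[C@@H](OC(C)=O)c1cc(OC)c(OC)c(OC)c1-c1cc(OC)c([O-])c(OC)c1 | intermediate (not isolated)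
17 | (7R,8S,9R)-2,3,3',4,5'-pentamethoxy-7,8-dimethyl-4'-oxo-6,7,8,9-tetrahydrospiro[benzo[7]annulene-5,1'-cyclohexane]-2',5'-dien-9-yl acetate | COC1=CC2(C=C(OC)C1=O)C[C@@H](C)[C@H](C)[C@@H](OC(C)=O)c1cc(OC)c(OC)c(OC)c12 | target

## Count and risk

Total steps: 9. Longest linear sequence: 9 steps (from 1 or 2 to 17).

Steps most likely to fail:

Step 9 (seven-membered para-C-alkylation at a β-branched primary carbon; competing intermolecular O-alkylation). Fallback, setting out from 15 and coming back at 17: the bond is made by a radical pathway instead of SN2. Finkelstein exchange of 15 (NaI, acetone, reflux) gives (1R,2S,3S)-4-iodo-2,3-dimethyl-1-ArT-butyl acetate F1. CsF in degassed DMSO then releases the cesium phenoxide iodide F2, which is irradiated at 390–427 nm. The photoexcited phenolate transfers an electron to its own C–I bond (SRN1-type), and the phenoxyl/primary-alkyl radical pair collapses at the para carbon to give 17; radical C–C formation is far less sensitive to β-branching.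

Step 8 (the hydroxy tosylate 14 can close to the 2-aryl-tetrahydrofuran before it is acetylated). Fallback, setting out from 13 and coming back at 15: the two hydroxyls are differentiated by protection instead of by rate. TBSCl/imidazole (CH2Cl2, 0 °C) silylates only the primary alcohol to give (1R,2S,3S)-4-(tert-butyldimethylsilyloxy)-2,3-dimethyl-1-ArT-butan-1-ol F3. Ac2O/DMAP/pyridine gives (1R,2S,3S)-4-(tert-butyldimethylsilyloxy)-2,3-dimethyl-1-ArT-butyl acetate F4. AcOH/THF/H2O removes the alkyl TBS group (the aryl TIPS ether is acid-stable) to give (1R,2S,3S)-4-hydroxy-2,3-dimethyl-1-ArT-butyl acetate F5. TsCl/pyridine at 0 °C then gives 15, with no free benzylic hydroxyl present once the leaving group is in place.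

Step 3 (enantio- and diastereoselectivity of crotylboration on the ortho-aryl benzaldehyde). Fallback, setting out from 4 and coming back at 10: the lactone is built through a butenolide instead of a crotylation. ProPhenol/Me2Zn-catalysed addition of ethyl propiolate to 4 (ligand enantiomer that delivers the R carbinol) gives ethyl (R)-4-hydroxy-4-ArT-but-2-ynoate F6. Me2CuLi (2.5 equiv, THF, −78 °C) adds methyl syn across the ynoate and the Z-hydroxy enoate lactonizes to (R)-4-methyl-5-ArT-furan-2(5H)-one F7. Hydrogenation (H2, Rh/Al2O3, EtOAc) delivers hydrogen to the face opposite the C5 aryl group, giving the cis lactone 10.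

Further compounds
F1 | step 9 | (1R,2S,3S)-4-iodo-2,3-dimethyl-1-ArT-butyl acetate | IC[C@@H](C)[C@H](C)[C@@H](OC(C)=O)c1cc(OC)c(OC)c(OC)c1-c1cc(OC)c(O[Si](C(C)C)(C(C)C)C(C)C)c(OC)c1
F2 | step 9 | cesium phenoxide of desilylated F1 | [Cs+].IC[C@@H](C)[C@H](C)[C@@H](OC(C)=O)c1cc(OC)c(OC)c(OC)c1-c1cc(OC)c([O-])c(OC)c1
F3 | step 8 | (1R,2S,3S)-4-(tert-butyldimethylsilyloxy)-2,3-dimethyl-1-ArT-butan-1-ol | CC(C)(C)[Si](C)(C)OC[C@@H](C)[C@H](C)[C@@H](O)c1cc(OC)c(OC)c(OC)c1-c1cc(OC)c(O[Si](C(C)C)(C(C)C)C(C)C)c(OC)c1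
F4 | step 8 | (1R,2S,3S)-4-(tert-butyldimethylsilyloxy)-2,3-dimethyl-1-ArT-butyl acetate | CC(C)(C)[Si](C)(C)OC[C@@H](C)[C@H](C)[C@@H](OC(C)=O)c1cc(OC)c(OC)c(OC)c1-c1cc(OC)c(O[Si](C(C)C)(C(C)C)C(C)C)c(OC)c1
F5 | step 8 | (1R,2S,3S)-4-hydroxy-2,3-dimethyl-1-ArT-butyl acetate | OC[C@@H](C)[C@H](C)[C@@H](OC(C)=O)c1cc(OC)c(OC)c(OC)c1-c1cc(OC)c(O[Si](C(C)C)(C(C)C)C(C)C)c(OC)c1
F6 | step 3 | ethyl (R)-4-hydroxy-4-ArT-but-2-ynoate | CCOC(=O)C#C[C@@H](O)c1cc(OC)c(OC)c(OC)c1-c1cc(OC)c(O[Si](C(C)C)(C(C)C)C(C)C)c(OC)c1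
F7 | step 3 | (R)-4-methyl-5-ArT-furan-2(5H)-one | O=C1C=C(C)[C@@H](O1)c2cc(OC)c(OC)c(OC)c2-c3cc(OC)c(O[Si](C(C)C)(C(C)C)C(C)C)c(OC)c3
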